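The earlier runs and the new flask were generated by integration with made-up constants; the scatter is artificial.

Q is the substrate, and you want to know how much of it stands as L after 2.0 h in flasks with one charge.

| flask | Q | temperature | remark | time |
|---|---|---|---|---|
| grey | 0.13 M | 45 °C | run made earlier |  |
| amber | 0.30 M | 65 °C | run made earlier |  |
| south-east | 0.20 M | 65 °C |  | 2.0 h |
| east | 0.20 M | 50 °C |  | 2.0 h |
| south-west | 0.20 M | 80 °C |  | 2.0 h |
| north-west | 0.20 M |  | at 50 °C until 40 min, from then on at 80 °C | 2.0 h |

| run | time / h | L / % | Q / % |
|---|---|---|---|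
| grey | 0.500 | 0 | 95.8 |
| grey | 0.833 | 0.7 | 92.7 |
| grey | 2.00 | 0.9 | 83.7 |
| grey | 4.00 | 1.2 | 71.6 |
| grey | 6.00 | 1.1 | 63.6 |
| amber | 0.200 | 0.7 | 82.8 |
| amber | 0.333 | 2.1 | 74.0 |
| amber | 0.667 | 3.2 | 60.0 |
| amber | 1.33 | 4.0 | 45.3 |
| amber | 2.50 | 6.0 | 37.5 |

(standard deviation of a reading: 0.5 percentage points)
- in percentages every species weighs as the Q in it: one J counts as two
- for L the D are counted in
- as a solid, counted per litre of solution: D
- steps thought possible: Q -> L; 2 Q <-> J; Q <-> X; D <-> L; L -> E
1. the best flask by amount of L, in percent of the Q charged; "all alike" if 1.5 percentage points covers them all (south-east / east / south-west / north-west / all alike)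
2. amount of L at the end, in percent of the Q charged, south-east
3. amount of L at the end, in percent of the Q charged, east
4. amount of L at the end, in percent of the Q charged, south-west
5. amount of L at the end, in percent of the Q charged, north-west

Fold each run into one dimensionless number, the share: L found divided by Q gone, both as fractions of the charge. This is the run's selectivity, and you can treat it as a gain that turns Q lost into L. At its last reading grey gives 0.0302 and amber 0.0960, so from grey at 45 °C to amber at 65 °C the share reads higher by a factor of 3.18. That is a rough reading, since grey's L of 1.1% carries a scatter of 0.5 percentage points. It also mixes in charge and time of reading, though in charge the flasks asked about stand between the two runs at 0.20 M.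

Take that factor as an effect of temperature, which is my assumption, stretch it geometrically from 65 °C to 80 °C, and you get my hot share, the expected fraction of lost Q found as L at that temperature: 0.228. Borrow amber's loss of 62 points, which is my assumption, and south-west should hold about 0.143 of the charge as L. Its share is higher than amber's, so I put south-west first, with north-west, cold for its first 40 min, behind it.

Is one number enough? Not quite. Within amber the share climbs from 0.0407 at 0.200 h to 0.0960 at 2.50 h, so it depends on when you read.

The forecast also chose south-west, with 4.2% south-east, 1.4% east, 7% south-west and 6% north-west, reasoning that when hot “formation is faster, but so is loss to J and E”. For south-west my figure is higher than the forecast's.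

South-west is the best flask with 18.4%, above both estimates; north-west gives 13.8%, south-east 4.70% and east 1.03%.

    Q → L (k = 6.12 × 10⁻⁵ s⁻¹, Ea = 113 kJ mol⁻¹)
    2 Q ⇌ J (K = 13.5 M⁻¹, k = 5.79 × 10⁻⁴ M⁻¹ s⁻¹, Ea = 68.0 kJ mol⁻¹, ΔH = 33.0 kJ mol⁻¹)
    Q ⇌ X (K = 0.378, k = 8.03 × 10⁻⁴ s⁻¹, Ea = 108 kJ mol⁻¹, ΔH = −36.0 kJ mol⁻¹)
    D ⇌ L, rate k4*(cs4 - [L]) while solid is left; crystals form when [L] > cs4 (solubility = 15.0 mM, k = 0.00198 s⁻¹)
    L → E (k = 4.84 × 10⁻⁵ s⁻¹, Ea = 118 kJ mol⁻¹)
    (constants at 80 °C)

At 2.00 h south-west holds 33.3% as J and 12.9% as X, both counted in the Q gone. Its share comes to 0.274, higher than my 0.228. Now read the same south-west flask early: at 0.500 h Q stands at 53.6%, so the hot share promises 0.106 of the charge as L. The computed south-west flask holds 6.92% at that time, lower than that.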